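**Remark on the chemistry:** the β-dicarbonyl compounds 9, 11, 12 and 19 and the hydroxyquinone 23 are each written in one tautomeric form. They will exist largely as enols, so the stereocentres of 11 and 12 are labile and have no bearing on the achiral target.

## Analysis of the target

- The target 23 consists of a 2,5-dihydroxy-1,4-naphthoquinone (benzenoid ring B, quinone ring C) that carries a 2,4-dihydroxy-6-methylbenzoyl group (ring A) on C6 and a 4-hydroxy-2-pyranone (ring D) linked to C7 through one methylene carbon.
- It has no stereocentre, so every difficulty is one of regiochemistry and functional-group tolerance.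
- The sensitive groups are the hydroxyquinone (bases, nucleophiles, reductants), the pyranone (acidic, oxidisable enol, opened by hydroxide) and the free resorcinol.
- The molecule is an uncyclised polyketide: C5 of the pyranone, or the open 3,5-dioxo chain behind it, can undergo aldol condensation with the diaryl ketone, so strong acid or base must be avoided once that chain is in place.
- The hardest bond is the ketone bridge. It is flanked by four ortho substituents (OH and CH3 on ring A, the C5 hydroxyl and the C7 methylene on ring B), so neither addition of an aryl nucleophile to an acyl derivative nor a Friedel–Crafts acylation is credible.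
- C5, C6 and C7 carry three different contiguous substituents, and ring C needs oxygen at C1, C2 and C4 only.
- The strategy rests on ring A being a 4-acyl-5-methylresorcinol, the dehydrogenation product of a 4-acyl-5-methylcyclohexane-1,3-dione. Such a dione forms when the central carbon of a 1,3-diketone adds to a crotonate and the acetyl methyl then closes on the ester. The ketone carbon can therefore arrive on the naphthalene as part of a soft enolate, and ring A is grown around it.
- Ring C, with oxygen at C1, C2 and C4, is a masked 1,2,4-trimethoxybenzene ring that can be carried unchanged from acid 1.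

## Retrosynthetic reasoning

**23 to 21.** No carbon–carbon bond is cut. The six phenolic hydroxyls are traced back to methyl ethers, and the quinone to the 1,2,4-trimethoxy ring of 21. Ether cleavage gives the hexaphenol 22, whose trihydroxylated ring is a hydroxyhydroquinone that passes to the quinone on aerobic work-up. This is placed last because neither the hydroxyquinone nor the free resorcinol would survive the enolate, Lewis acid and oxidation steps before it, and because no oxygen has to be introduced.

**21 to 19, 18, and 15 + 17.** The pyranone is opened at its O1–C2 bond to the dioxinone ketone 19, which closes to the pyranone on heating through the acylketene 20. 19 comes from alcohol 18 by oxidation. In 18 the bond between the carbinol carbon and the dioxinone methylene is cut, giving aldehyde 15 and silyl dienol ether 17, which is made from the commercial dioxinone 16. The dioxinone keeps the 3,5-dioxo chain masked until a neutral, thermal step, so the chain never meets base while the diaryl ketone is within reach.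

**15 to 14, 13 and 12.** The aldehyde is carried as the diethyl acetal of 14, which is stable to every basic step before it. The ring A methyl ethers of 14 go back to the resorcinol 13. 13 goes back to the dione 12 by removal of two hydrogens; no skeletal bond changes.

**12 to 9 + 10.** This is the central disconnection. In ring A of 12 the C4–C5 bond (conjugate addition) and the C1–C2 bond (ester condensation) are cut, giving the naphthoyl acetone 9 and crotonate 10. The cut is made here because it removes the crowded ketone from the list of bonds to be formed: the ketone carbon is already on the naphthalene, and ring A is assembled from a four-carbon ester by two enolate reactions. The forward step must add 10 at the central carbon of 9 and close the ring through the adduct 11 before the acetyl group is lost.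

**9 to 8.** The bond between C2 and C3 of the butanedione chain is cut. The methyl ketone 8 is acylated on its only enolisable carbon by an acetate ester.

**8 to 7, and 7 to 4 + 6.** The methyl ether 8 comes from naphthol 7. In 7 the C1–C2 and C3–C4 bonds of the naphthalene are cut. Anhydride 4 supplies the oxygenated ring with C1 and C4, and ynone 6 supplies C2 with its acetyl group and C3 with the acetal chain. The anionic annulation with decarboxylation fixes the acetyl group next to the new hydroxyl, which is the C5/C6 relationship of the target.

**6 to 5, and 4 to 3, 2 and 1.** Ynone 6 is the C-acetylation product of alkyne 5. Anhydride 4 is the cyclodehydration product of diacid 3. In 3 the benzylic carbon–carboxyl bond is cut to give toluic acid 2, and in 2 the aryl–methyl bond is cut to give acid 1. The only free position of 1 next to the carboxyl group is the one that must carry the new carbon.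

## Alternatives that were turned down

**Alternative 1: aryne insertion.**
- Disconnection: both bonds from ring B to its carbon substituents, C6–C(O) and C7–CH2, are cut at once. This leads to the naphthalyne precursor A2 and the aryl pyranonylmethyl ketone A3.
- Forward key step: fluoride releases the aryne from A2. The enolate carbon of A3 attacks the aryne carbon remote from the methoxy-bearing position, the aryl anion adds to the ketone, and the four-membered alkoxide fragments to A1.
- For it: it is the most convergent plan. Ring A, the ketone, the naphthalene and the pyranone are joined in one operation, and the inductive bias of the neighbouring methoxy group points the right way. On convergence it is clearly stronger than the chosen route, which is linear from 7 onwards.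
- Against it:
  - Insertion into a C–C bond is dependable only when the methylene is doubly activated. In A3 it is a ketone α-carbon with only vinylogous help from the pyranone.
  - The aryl anion must add to a ketone that already bears two ortho substituents. Proton transfer would give simple α-arylation, and the pyranone ring carbons and oxygen compete as nucleophiles.
  - A2 needs an ortho silyl triflate on a tetraoxygenated naphthalene, which costs a separate multistep sequence.
  - The pyranone methyl ether of A1 must still be cleaved.
- Comparison: the chosen route gives up convergence. In return both ring A bonds are made by enolate reactions with fixed connectivity, and the hindered ketone is never the electrophile.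

**Alternative 2: halogen-directed quinone Diels–Alder.**
- Disconnection: ring B is cut at C4a–C5 and C8–C8a into the bromoquinone A6 (ring C) and the vinylketene acetal A5.
- Forward key step: cycloaddition with the regiochemistry set by the bromine, then loss of hydrogen halide and of the silyl ether aromatises ring B to A4.
- For it: it reaches the naphthoquinone at the final oxidation level in one step, with the C2 oxygen and the C5 hydroxyl placed correctly. On speed to the core and on avoiding a late oxidation it is stronger than the chosen route.
- Against it: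
  - A4 carries an ester at C6 and a methyl group at C7, so the two hardest bonds are still missing.
  - The ester would have to take an aryl nucleophile between two ortho substituents, and the methyl group would have to be functionalised at the benzylic position, both on a base- and nucleophile-sensitive methoxyquinone.
  - The quinone would have to be reduced and protected again, which gives back the steps saved.
- Comparison: the chosen route needs more steps to reach ring B. It arrives there with the ketone carbon (the acetyl group of 7) and the two-carbon side chain already in place.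

**Alternative 3: toluate anion annulation.**
- Disconnection: ring B is cut at the benzylic carbon–acyl carbon bond and the methyl carbon–ester carbon bond, leading to the toluate A8 and an acetyl unit.
- Forward key step: lateral lithiation of A8, acylation by an acetyl amide, and condensation of the new methyl ketone enolate on the ester give the naphthalenediol A7.
- For it: a one-flask entry to a naphthalene with four differentiated oxygens from a simple benzoate. This is shorter than the three steps from 1 to 4 plus the annulation of the chosen route.
- Against it: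
  - The ring formed carries only hydrogen and oxygen at the positions that become C6 and C7.
  - The aroyl group would have to be introduced by acylation between the two hydroxyls with a doubly ortho-substituted acyl donor, in competition with the more reactive position para to the C1 hydroxyl of A7.
  - The C3 hydroxyl of A7 would have to be exchanged for carbon by sulfonylation and cross-coupling next to that new ketone.
  - The other ring has two oxygens where three are needed, so a further C–H oxidation is required, with the risk of oxidising the wrong ring.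
- Comparison: in the chosen route the three oxygens of ring C come with 1, and both carbon substituents of ring B are set by the annulation of 4 with 6.

Key step: step 8

## Route

Step 1
Reactants: 1 2,4,5-trimethoxybenzoic acid
Product: 2 3,4,6-trimethoxy-2-methylbenzoic acid
Conditions: s-BuLi (2.2 equiv), TMEDA, THF, −78 °C; MeI; aq. HCl
Reagents that add atoms: iodomethane, CI
Why: Directed ortho-metalation of the unprotected acid: the lithium carboxylate–s-BuLi–TMEDA complex should remove the one hydrogen that lies between the carboxylate and a methoxy group (C6), and the aryllithium is then methylated.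

Step 2
Reactants: 2 3,4,6-trimethoxy-2-methylbenzoic acid
Product: 3 2-(carboxymethyl)-3,4,6-trimethoxybenzoic acid
Conditions: LiN(i-Pr)2 (2.3 equiv), THF, −78 → 0 °C; poured onto excess solid CO2; aq. HCl
Reagents that add atoms: carbon dioxide, O=C=O
Why: Lateral lithiation of an ortho-toluic acid: the carboxylate-assisted benzylic dianion is carboxylated at carbon, the established way from ortho-toluic acids to homophthalic acids; inverse quenching into excess CO2 prevents proton exchange with the product.

Step 3
Reactants: 3 2-(carboxymethyl)-3,4,6-trimethoxybenzoic acid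
Product: 4 5,6,8-trimethoxy-1H-isochromene-1,3(4H)-dione
Conditions: Ac2O, toluene, 90 °C
Reagents that add atoms: none
Why: Cyclodehydration of a homophthalic acid to its six-membered anhydride through the mixed anhydride; without added base the acidic C4 position is not acetylated.

Step 4
Reactants: 5 4,4-diethoxybut-1-yne
Product: 6 6,6-diethoxyhex-3-yn-2-one
Conditions: n-BuLi, THF, −78 °C; MeC(O)N(OMe)Me, −78 → 0 °C; AcOH quench
Reagents that add atoms: N-methoxy-N-methylacetamide, CC(=O)N(C)OC
Why: Acylation of a lithium acetylide with a Weinreb amide: the chelated tetrahedral adduct prevents a second addition and releases the ynone on quenching, and the acetal is inert to the base.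

Step 5
Reactants: 4 5,6,8-trimethoxy-1H-isochromene-1,3(4H)-dione, 6 6,6-diethoxyhex-3-yn-2-one
Product: 7 1-[3-(2,2-diethoxyethyl)-1-hydroxy-5,6,8-trimethoxynaphthalen-2-yl]ethan-1-one
Conditions: NaH (1.05 equiv), THF, 0 °C; then 6, 0 °C → rt; AcOH quench
Reagents that add atoms: none
Why: Tamura annulation: the C4 anion of the anhydride adds to the alkyne carbon β to the ketone, the new carbanion closes on the aryl-bound anhydride carbonyl, and decarboxylation aromatises to the peri-hydroxynaphthalene, which places the acetyl group next to the hydroxyl and the acetal chain at C3. One equivalent of base is consumed entirely as the stabilised anhydride anion, so nothing remains to deprotonate the propargylic position of 6.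

Step 6
Reactants: 7 1-[3-(2,2-diethoxyethyl)-1-hydroxy-5,6,8-trimethoxynaphthalen-2-yl]ethan-1-one
Product: 8 1-[3-(2,2-diethoxyethyl)-1,5,6,8-tetramethoxynaphthalen-2-yl]ethan-1-one
Conditions: MeI, K2CO3, DMF, 50 °C
Reagents that add atoms: iodomethane, CI
Why: Williamson O-methylation of the chelated naphthol; K2CO3 is too weak to enolise the methyl ketone for C-alkylation, and the acetal is stable to base.

Step 7
Reactants: 8 1-[3-(2,2-diethoxyethyl)-1,5,6,8-tetramethoxynaphthalen-2-yl]ethan-1-one
Product: 9 1-[3-(2,2-diethoxyethyl)-1,5,6,8-tetramethoxynaphthalen-2-yl]butane-1,3-dione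
Conditions: NaH (2.5 equiv), EtOAc (excess), THF, 60 °C; AcOH quench
Reagents that add atoms: ethyl acetate, CCOC(C)=O
Why: Crossed Claisen condensation: the acetyl methyl is the only enolisable position of 8, its sodium enolate is acylated by ethyl acetate, and the product leaves the equilibrium as its diketonate.

Step 8
Reactants: 9 1-[3-(2,2-diethoxyethyl)-1,5,6,8-tetramethoxynaphthalen-2-yl]butane-1,3-dione, 10 ethyl (E)-but-2-enoate
Product: 12 rac-(4S,5R)-4-[3-(2,2-diethoxyethyl)-1,5,6,8-tetramethoxynaphthalene-2-carbonyl]-5-methylcyclohexane-1,3-dione (trans), via Michael adduct 11 (not isolated)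
Conditions: NaOEt (1.2 equiv), EtOH, reflux; cold aq. NaH2PO4
Reagents that add atoms: none
Why: Ethoxide deprotonates 9 between its carbonyl groups, and this stabilised enolate adds through carbon to the β-carbon of 10, forming the C4–C5 bond of the future ring A and giving 11 after proton transfer. Equilibration then supplies a small amount of the acetyl-methyl enolate of 11, which attacks the ester carbonyl (C2–C1 bond) and expels ethoxide; the released ethoxide deprotonates the cyclic tricarbonyl product at once, and this delocalised enolate is the thermodynamic sink that pulls both reversible events forward. The closest known reaction type is the Michael–Dieckmann condensation of acetoacetates and 1,3-diketones with crotonates, which gives dihydroorsellinates and 4-acylcyclohexane-1,3-diones. The one ring is closed in the 6-exo-trig mode, with the enolate double bond exocyclic to the forming ring. Both new stereocentres (C4 and C5) are racemic; C4 lies between carbonyl groups and epimerises freely, so the trans isomer with both substituents equatorial should result from thermodynamic control, and both centres are erased in step 9. The step needs cyclisation at carbon and not at oxygen, and ring closure before retro-Claisen loss of the acetyl group: only the central carbon of the monoanion is nucleophilic, only the acetyl methyl can reach the ester through a six-membered transition state because the aryl side has no α-hydrogen, the aroyl carbonyl is screened from ethoxide by its two ortho substituents, and the small excess of base keeps nearly all ethoxide bound as enolate. The acetal and the aryl methyl ethers are inert to ethoxide, and ethanol as solvent makes any acetal or ester exchange degenerate.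

Step 9
Reactants: 12 rac-(4S,5R)-4-[3-(2,2-diethoxyethyl)-1,5,6,8-tetramethoxynaphthalene-2-carbonyl]-5-methylcyclohexane-1,3-dione
Product: 13 [3-(2,2-diethoxyethyl)-1,5,6,8-tetramethoxynaphthalen-2-yl](2,4-dihydroxy-6-methylphenyl)methanone
Conditions: DDQ (1.2 equiv), 1,4-dioxane, 80 °C
Reagents that add atoms: none
Why: Dehydrogenation of a cyclohexane-1,3-dione to a resorcinol: DDQ should abstract hydride from C5 of the enol conjugated with the aroyl group, and loss of a proton from C6 with tautomerisation gives the aromatic ring, removing both stereocentres. The medium is anhydrous and only weakly acidic, so the acetal should persist, and the benzylic methylene is deactivated towards hydride loss by the ortho ketone.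

Step 10
Reactants: 13 [3-(2,2-diethoxyethyl)-1,5,6,8-tetramethoxynaphthalen-2-yl](2,4-dihydroxy-6-methylphenyl)methanone
Product: 14 [3-(2,2-diethoxyethyl)-1,5,6,8-tetramethoxynaphthalen-2-yl](2,4-dimethoxy-6-methylphenyl)methanone
Conditions: MeI (excess), K2CO3, DMF, 60 °C
Reagents that add atoms: iodomethane, CI
Why: Double Williamson etherification, with warming for the hydrogen-bonded ortho hydroxyl; the methyl ethers shield ring A from the hypervalent iodine oxidant of step 14 and leave with the other four in step 16.

Step 11
Reactants: 14 [3-(2,2-diethoxyethyl)-1,5,6,8-tetramethoxynaphthalen-2-yl](2,4-dimethoxy-6-methylphenyl)methanone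
Product: 15 2-[3-(2,4-dimethoxy-6-methylbenzoyl)-4,5,7,8-tetramethoxynaphthalen-2-yl]acetaldehyde
Conditions: 2 M HCl (cat.), THF–H2O, rt
Reagents that add atoms: water, O
Why: Acid-catalysed acetal hydrolysis; dilute acid at room temperature leaves the aryl methyl ethers and the hindered ketone untouched, and the enolisable aldehyde is used without storage.

Step 12
Reactants: 16 2,2,6-trimethyl-4H-1,3-dioxin-4-one
Product: 17 trimethyl[(2,2-dimethyl-4-methylidene-4H-1,3-dioxin-6-yl)oxy]silane
Conditions: LiN(i-Pr)2, THF, −78 °C; Me3SiCl, −78 °C → rt
Reagents that add atoms: chlorotrimethylsilane, C[Si](C)(C)Cl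
Why: γ-Deprotonation of the dioxinone gives the extended enolate, which is silylated on oxygen to the known silyl dienol ether.

Step 13
Reactants: 15 2-[3-(2,4-dimethoxy-6-methylbenzoyl)-4,5,7,8-tetramethoxynaphthalen-2-yl]acetaldehyde, 17 trimethyl[(2,2-dimethyl-4-methylidene-4H-1,3-dioxin-6-yl)oxy]silane
Product: 18 6-{3-[3-(2,4-dimethoxy-6-methylbenzoyl)-4,5,7,8-tetramethoxynaphthalen-2-yl]-2-hydroxypropyl}-2,2-dimethyl-4H-1,3-dioxin-4-one (racemic)
Conditions: BF3·OEt2 (1.1 equiv), CH2Cl2, −78 °C; aq. NaHCO3
Reagents that add atoms: none
Why: Vinylogous Mukaiyama aldol addition: the BF3-activated aldehyde is attacked by the terminal methylene carbon of 17, which avoids the basic conditions under which an arylacetaldehyde enolises, and the diaryl ketone with four ortho substituents is too hindered to compete. The carbinol centre forms without control (racemic) and is removed in step 14.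

Step 14
Reactants: 18 6-{3-[3-(2,4-dimethoxy-6-methylbenzoyl)-4,5,7,8-tetramethoxynaphthalen-2-yl]-2-hydroxypropyl}-2,2-dimethyl-4H-1,3-dioxin-4-one
Product: 19 6-{3-[3-(2,4-dimethoxy-6-methylbenzoyl)-4,5,7,8-tetramethoxynaphthalen-2-yl]-2-oxopropyl}-2,2-dimethyl-4H-1,3-dioxin-4-one
Conditions: Dess–Martin periodinane, CH2Cl2, 0 °C → rt
Reagents that add atoms: none
Why: Dess–Martin oxidation of a secondary alcohol under near-neutral conditions; the fully methylated aryl rings and the dioxinone are inert to the reagent.

Step 15
Reactants: 19 6-{3-[3-(2,4-dimethoxy-6-methylbenzoyl)-4,5,7,8-tetramethoxynaphthalen-2-yl]-2-oxopropyl}-2,2-dimethyl-4H-1,3-dioxin-4-one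
Product: 21 6-{[3-(2,4-dimethoxy-6-methylbenzoyl)-4,5,7,8-tetramethoxynaphthalen-2-yl]methyl}-4-hydroxy-2H-pyran-2-one, via acylketene 20 (not isolated)
Conditions: toluene (0.01 M), 110 °C
Reagents that add atoms: none
Why: Thermal retro-hetero-Diels–Alder loss of acetone from the dioxinone gives acylketene 20, whose ketone enol adds through oxygen to the ketene carbon to close the 4-hydroxy-2-pyranone. The dilute, neutral medium gives the active methylene no base with which to attack the diaryl ketone.

Step 16
Reactants: 21 6-{[3-(2,4-dimethoxy-6-methylbenzoyl)-4,5,7,8-tetramethoxynaphthalen-2-yl]methyl}-4-hydroxy-2H-pyran-2-one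
Product: 23 6-(2,4-dihydroxy-6-methylbenzoyl)-2,5-dihydroxy-7-[(4-hydroxy-2-oxo-2H-pyran-6-yl)methyl]naphthalene-1,4-dione (the target), via hexahydroxy leuco compound 22 (not isolated)
Conditions: BBr3 (excess), CH2Cl2, −78 °C → rt; H2O, 0 °C; then air, pH 7 buffer–EtOAc, rt
Reagents that add atoms: none
Why: Lewis-acid ether cleavage: BBr3 coordinates each methoxy oxygen and bromide removes the methyl group, giving after hydrolysis the hexaphenol 22. Its 1,2,4-trihydroxylated ring is a hydroxyhydroquinone and should be oxidised by air to the 2-hydroxy-1,4-quinone; no other ring of 22 has a para-dioxygen pattern, so only this quinone can form.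

## Compound list

1 | 2,4,5-trimethoxybenzoic acid | COc1cc(OC)c(C(=O)O)cc1OC | starting material
2 | 3,4,6-trimethoxy-2-methylbenzoic acid | Cc1c(C(=O)O)c(OC)cc(OC)c1OC | intermediate
3 | 2-(carboxymethyl)-3,4,6-trimethoxybenzoic acid | OC(=O)Cc1c(C(=O)O)c(OC)cc(OC)c1OC | intermediate
4 | 5,6,8-trimethoxy-1H-isochromene-1,3(4H)-dione | COc1cc(OC)c2c(c1OC)CC(=O)OC2=O | intermediate
5 | 4,4-diethoxybut-1-yne | C#CCC(OCC)OCC | starting material
6 | 6,6-diethoxyhex-3-yn-2-one | CC(=O)C#CCC(OCC)OCC | intermediate
7 | 1-[3-(2,2-diethoxyethyl)-1-hydroxy-5,6,8-trimethoxynaphthalen-2-yl]ethan-1-one | CC(=O)c1c(CC(OCC)OCC)cc2c(OC)c(OC)cc(OC)c2c1O | intermediate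
8 | 1-[3-(2,2-diethoxyethyl)-1,5,6,8-tetramethoxynaphthalen-2-yl]ethan-1-one | CC(=O)c1c(CC(OCC)OCC)cc2c(OC)c(OC)cc(OC)c2c1OC | intermediate
9 | 1-[3-(2,2-diethoxyethyl)-1,5,6,8-tetramethoxynaphthalen-2-yl]butane-1,3-dione | CC(=O)CC(=O)c1c(CC(OCC)OCC)cc2c(OC)c(OC)cc(OC)c2c1OC | intermediate
10 | ethyl (E)-but-2-enoate | C/C=C/C(=O)OCC | starting material
11 | ethyl 4-acetyl-5-[3-(2,2-diethoxyethyl)-1,5,6,8-tetramethoxynaphthalen-2-yl]-3-methyl-5-oxopentanoate (racemic diastereomer mixture) | CCOC(=O)CC(C)C(C(C)=O)C(=O)c1c(CC(OCC)OCC)cc2c(OC)c(OC)cc(OC)c2c1OC | intermediate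
12 | rac-(4S,5R)-4-[3-(2,2-diethoxyethyl)-1,5,6,8-tetramethoxynaphthalene-2-carbonyl]-5-methylcyclohexane-1,3-dione (trans; one enantiomer drawn) | C[C@@H]1CC(=O)CC(=O)[C@H]1C(=O)c1c(CC(OCC)OCC)cc2c(OC)c(OC)cc(OC)c2c1OC | intermediate
13 | [3-(2,2-diethoxyethyl)-1,5,6,8-tetramethoxynaphthalen-2-yl](2,4-dihydroxy-6-methylphenyl)methanone | Cc1cc(O)cc(O)c1C(=O)c1c(CC(OCC)OCC)cc2c(OC)c(OC)cc(OC)c2c1OC | intermediate
14 | [3-(2,2-diethoxyethyl)-1,5,6,8-tetramethoxynaphthalen-2-yl](2,4-dimethoxy-6-methylphenyl)methanone | Cc1cc(OC)cc(OC)c1C(=O)c1c(CC(OCC)OCC)cc2c(OC)c(OC)cc(OC)c2c1OC | intermediate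
15 | 2-[3-(2,4-dimethoxy-6-methylbenzoyl)-4,5,7,8-tetramethoxynaphthalen-2-yl]acetaldehyde | Cc1cc(OC)cc(OC)c1C(=O)c1c(CC=O)cc2c(OC)c(OC)cc(OC)c2c1OC | intermediate
16 | 2,2,6-trimethyl-4H-1,3-dioxin-4-one | CC1=CC(=O)OC(C)(C)O1 | starting material
17 | trimethyl[(2,2-dimethyl-4-methylidene-4H-1,3-dioxin-6-yl)oxy]silane | C=C1C=C(O[Si](C)(C)C)OC(C)(C)O1 | intermediate
18 | 6-{3-[3-(2,4-dimethoxy-6-methylbenzoyl)-4,5,7,8-tetramethoxynaphthalen-2-yl]-2-hydroxypropyl}-2,2-dimethyl-4H-1,3-dioxin-4-one (racemic) | Cc1cc(OC)cc(OC)c1C(=O)c1c(CC(O)CC2=CC(=O)OC(C)(C)O2)cc2c(OC)c(OC)cc(OC)c2c1OC | intermediate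
19 | 6-{3-[3-(2,4-dimethoxy-6-methylbenzoyl)-4,5,7,8-tetramethoxynaphthalen-2-yl]-2-oxopropyl}-2,2-dimethyl-4H-1,3-dioxin-4-one | Cc1cc(OC)cc(OC)c1C(=O)c1c(CC(=O)CC2=CC(=O)OC(C)(C)O2)cc2c(OC)c(OC)cc(OC)c2c1OC | intermediate
20 | 6-[3-(2,4-dimethoxy-6-methylbenzoyl)-4,5,7,8-tetramethoxynaphthalen-2-yl]hex-1-ene-1,3,5-trione (acylketene) | Cc1cc(OC)cc(OC)c1C(=O)c1c(CC(=O)CC(=O)C=C=O)cc2c(OC)c(OC)cc(OC)c2c1OC | intermediate
21 | 6-{[3-(2,4-dimethoxy-6-methylbenzoyl)-4,5,7,8-tetramethoxynaphthalen-2-yl]methyl}-4-hydroxy-2H-pyran-2-one | Cc1cc(OC)cc(OC)c1C(=O)c1c(Cc2cc(O)cc(=O)o2)cc2c(OC)c(OC)cc(OC)c2c1OC | intermediate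
22 | 6-{[3-(2,4-dihydroxy-6-methylbenzoyl)-4,5,7,8-tetrahydroxynaphthalen-2-yl]methyl}-4-hydroxy-2H-pyran-2-one | Cc1cc(O)cc(O)c1C(=O)c1c(Cc2cc(O)cc(=O)o2)cc2c(O)c(O)cc(O)c2c1O | intermediate
23 | 6-(2,4-dihydroxy-6-methylbenzoyl)-2,5-dihydroxy-7-[(4-hydroxy-2-oxo-2H-pyran-6-yl)methyl]naphthalene-1,4-dione | Cc1cc(O)cc(O)c1C(=O)c1c(Cc2cc(O)cc(=O)o2)cc2c(c1O)C(=O)C=C(O)C2=O | target

## Step count and least certain steps

Total step count: 16. Longest linear sequence: 14 steps (steps 1–3, 5–11 and 13–16, from 1 to 23); steps 4 and 12 are side branches.

**Step 8 (key step).**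
- What may go wrong: retro-Claisen loss of the acetyl group from the adduct 11 by ethoxide before the ring closes, or reversal of the slow conjugate addition to the β-substituted ester, so that 9 is returned or degraded.
- Fallback: the two bond formations are separated. Starting from 9 and 10, the conjugate addition is run with a catalytic, non-nucleophilic base (Cs2CO3 in MeCN at 60 °C) and 11 is isolated. 11 is then treated with LiN(SiMe3)2 (3 equiv) in THF at −78 to 0 °C. This forms the dianion at the central carbon and the acetyl methyl, and the terminal carbanion closes on the ester with no alkoxide present until the ring exists. The sequence comes back to the route at 12 and makes no compound outside the list.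

**Step 9.**
- What may go wrong: attack of the nucleophilic enol carbon C2 of the dione on DDQ to give quinol ether adducts instead of hydride transfer, charge-transfer oxidation of the tetramethoxynaphthalene or its benzylic methylene, or loss of the acetal to the acidic hydroquinone by-product.
- Fallback: aromatisation with concomitant etherification instead of hydride abstraction. Starting from 12, iodine in refluxing methanol (enol ether formation, α-iodination, loss of HI) should give (2-hydroxy-4-methoxy-6-methylphenyl)[3-(2,2-dimethoxyethyl)-1,5,6,8-tetramethoxynaphthalen-2-yl]methanone F1, with the acetal exchanged to the dimethyl acetal. Methylation of the chelated hydroxyl as in step 10 gives (2,4-dimethoxy-6-methylphenyl)[3-(2,2-dimethoxyethyl)-1,5,6,8-tetramethoxynaphthalen-2-yl]methanone F2. Aqueous acid as in step 11 then comes back to the route at 15.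

**Step 16.**
- What may go wrong: incomplete cleavage of the least activated ether (para-methoxy of ring A) giving partly methylated mixtures, over-oxidation or condensation of the very electron-rich polyphenol 22 during the aerobic work-up, or acid-promoted aldol closure of the pyranone onto the diaryl ketone on long exposure to the Lewis acid.
- Fallback: the quinone is set by a defined oxidant before the pyranone exists, and fewer ethers are left for the end.
  - Starting from 18, (NH4)2Ce(NO3)6 in MeCN–H2O at 0 °C should oxidise the trimethoxy ring to 6-{3-[3-(2,4-dimethoxy-6-methylbenzoyl)-4,7-dimethoxy-5,8-dioxo-5,8-dihydronaphthalen-2-yl]-2-hydroxypropyl}-2,2-dimethyl-4H-1,3-dioxin-4-one F3. No oxidisable enol is present at this stage.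
  - Dess–Martin oxidation gives 6-{3-[3-(2,4-dimethoxy-6-methylbenzoyl)-4,7-dimethoxy-5,8-dioxo-5,8-dihydronaphthalen-2-yl]-2-oxopropyl}-2,2-dimethyl-4H-1,3-dioxin-4-one F4.
  - Heating in toluene gives, through 6-[3-(2,4-dimethoxy-6-methylbenzoyl)-4,7-dimethoxy-5,8-dioxo-5,8-dihydronaphthalen-2-yl]hex-1-ene-1,3,5-trione F5, the pyranone 6-{[3-(2,4-dimethoxy-6-methylbenzoyl)-4,7-dimethoxy-5,8-dioxo-5,8-dihydronaphthalen-2-yl]methyl}-4-hydroxy-2H-pyran-2-one F6.
  - BBr3 then has to cleave only four ethers, two of them activated, and the sequence comes back at 23.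

**Step 1.**
- What may go wrong: competing lithiation at C3 between the two methoxy groups, displacement of the ortho methoxy group or addition of s-BuLi to the carboxylate, and over-alkylation through lateral lithiation of 2.
- Fallback: the tertiary amide is used as the directing group, which dominates the methoxy groups.
  - Starting from 1, the acid chloride (SOCl2) and Et2NH give N,N-diethyl-2,4,5-trimethoxybenzamide F7.
  - s-BuLi–TMEDA and MeI give N,N-diethyl-3,4,6-trimethoxy-2-methylbenzamide F8.
  - Cp2Zr(H)Cl reduces the hindered amide to 3,4,6-trimethoxy-2-methylbenzaldehyde F9.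
  - NaClO2–NaH2PO4 with 2-methylbut-2-ene oxidises F9, coming back to the route at 2.

**Step 13.**
- What may go wrong: enolisation and self-condensation of the arylacetaldehyde 15, or Lewis-acid-induced closure of its enol oxygen onto the neighbouring ketone (benzopyrylium formation), ahead of the addition.
- Fallback: the electrophile is raised to the acid oxidation level, so no aldehyde meets a Lewis acid and step 14 is not needed.
  - Starting from 15, NaClO2–NaH2PO4 with 2-methylbut-2-ene gives [3-(2,4-dimethoxy-6-methylbenzoyl)-4,5,7,8-tetramethoxynaphthalen-2-yl]acetic acid F10.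
  - 1,1'-Carbonyldiimidazole gives 1-{[3-(2,4-dimethoxy-6-methylbenzoyl)-4,5,7,8-tetramethoxynaphthalen-2-yl]acetyl}-1H-imidazole F11.
  - F11 is added to the lithium dienolate made from 16 and LiN(SiMe3)2 (excess, THF, −78 °C). C-acylation at the dienolate terminus comes back to the route at 19.

## Further compounds

F0 | step 8 | none | none
F1 | step 9 | (2-hydroxy-4-methoxy-6-methylphenyl)[3-(2,2-dimethoxyethyl)-1,5,6,8-tetramethoxynaphthalen-2-yl]methanone | Cc1cc(OC)cc(O)c1C(=O)c1c(CC(OC)OC)cc2c(OC)c(OC)cc(OC)c2c1OC
F2 | step 9 | (2,4-dimethoxy-6-methylphenyl)[3-(2,2-dimethoxyethyl)-1,5,6,8-tetramethoxynaphthalen-2-yl]methanone | Cc1cc(OC)cc(OC)c1C(=O)c1c(CC(OC)OC)cc2c(OC)c(OC)cc(OC)c2c1OC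
F3 | step 16 | 6-{3-[3-(2,4-dimethoxy-6-methylbenzoyl)-4,7-dimethoxy-5,8-dioxo-5,8-dihydronaphthalen-2-yl]-2-hydroxypropyl}-2,2-dimethyl-4H-1,3-dioxin-4-one (racemic) | Cc1cc(OC)cc(OC)c1C(=O)c1c(CC(O)CC2=CC(=O)OC(C)(C)O2)cc2c(c1OC)C(=O)C=C(OC)C2=O
F4 | step 16 | 6-{3-[3-(2,4-dimethoxy-6-methylbenzoyl)-4,7-dimethoxy-5,8-dioxo-5,8-dihydronaphthalen-2-yl]-2-oxopropyl}-2,2-dimethyl-4H-1,3-dioxin-4-one | Cc1cc(OC)cc(OC)c1C(=O)c1c(CC(=O)CC2=CC(=O)OC(C)(C)O2)cc2c(c1OC)C(=O)C=C(OC)C2=O
F5 | step 16 | 6-[3-(2,4-dimethoxy-6-methylbenzoyl)-4,7-dimethoxy-5,8-dioxo-5,8-dihydronaphthalen-2-yl]hex-1-ene-1,3,5-trione | Cc1cc(OC)cc(OC)c1C(=O)c1c(CC(=O)CC(=O)C=C=O)cc2c(c1OC)C(=O)C=C(OC)C2=O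
F6 | step 16 | 6-{[3-(2,4-dimethoxy-6-methylbenzoyl)-4,7-dimethoxy-5,8-dioxo-5,8-dihydronaphthalen-2-yl]methyl}-4-hydroxy-2H-pyran-2-one | Cc1cc(OC)cc(OC)c1C(=O)c1c(Cc2cc(O)cc(=O)o2)cc2c(c1OC)C(=O)C=C(OC)C2=O
F7 | step 1 | N,N-diethyl-2,4,5-trimethoxybenzamide | CCN(CC)C(=O)c1cc(OC)c(OC)cc1OC
F8 | step 1 | N,N-diethyl-3,4,6-trimethoxy-2-methylbenzamide | CCN(CC)C(=O)c1c(C)c(OC)c(OC)cc1OC
F9 | step 1 | 3,4,6-trimethoxy-2-methylbenzaldehyde | Cc1c(C=O)c(OC)cc(OC)c1OC
F10 | step 13 | [3-(2,4-dimethoxy-6-methylbenzoyl)-4,5,7,8-tetramethoxynaphthalen-2-yl]acetic acid | Cc1cc(OC)cc(OC)c1C(=O)c1c(CC(=O)O)cc2c(OC)c(OC)cc(OC)c2c1OC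
F11 | step 13 | 1-{[3-(2,4-dimethoxy-6-methylbenzoyl)-4,5,7,8-tetramethoxynaphthalen-2-yl]acetyl}-1H-imidazole | Cc1cc(OC)cc(OC)c1C(=O)c1c(CC(=O)n2ccnc2)cc2c(OC)c(OC)cc(OC)c2c1OC
A1 | alternative 1 | 6-{[3-(2,4-dimethoxy-6-methylbenzoyl)-4,5,7,8-tetramethoxynaphthalen-2-yl]methyl}-4-methoxy-2H-pyran-2-one | COc1cc(C)c(C(=O)c2c(Cc3cc(OC)cc(=O)o3)cc3c(OC)c(OC)cc(OC)c3c2OC)c(OC)c1
A2 | alternative 1 | 1,5,6,8-tetramethoxy-3-(trimethylsilyl)naphthalen-2-yl trifluoromethanesulfonate | COc1cc(OC)c2c(OC)c(OS(=O)(=O)C(F)(F)F)c([Si](C)(C)C)cc2c1OC
A3 | alternative 1 | 6-[2-(2,4-dimethoxy-6-methylphenyl)-2-oxoethyl]-4-methoxy-2H-pyran-2-one | COc1cc(C)c(C(=O)Cc2cc(OC)cc(=O)o2)c(OC)c1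
A4 | alternative 2 | methyl 1-hydroxy-6-methoxy-3-methyl-5,8-dioxo-5,8-dihydronaphthalene-2-carboxylate | COC(=O)c1c(C)cc2c(c1O)C(=O)C=C(OC)C2=O
A5 | alternative 2 | methyl 2-{methoxy[(trimethylsilyl)oxy]methylidene}-3-methylbut-3-enoate | C=C(C)C(C(=O)OC)=C(OC)O[Si](C)(C)C
A6 | alternative 2 | 2-bromo-5-methoxycyclohexa-2,5-diene-1,4-dione | COC1=CC(=O)C(Br)=CC1=O
A7 | alternative 3 | 6-(benzyloxy)-8-methoxynaphthalene-1,3-diol | COc1cc(OCc2ccccc2)cc2cc(O)cc(O)c12
A8 | alternative 3 | methyl 4-(benzyloxy)-2-methoxy-6-methylbenzoate | COC(=O)c1c(C)cc(OCc2ccccc2)cc1OC
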